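(The data come from a simulation on assumed constants; scatter was added.)

Set four recipes side by side and ask which keeps its target cleanest.

| setting | zeta | epsilon | eta | theta | Wednesday's | Friday's | Tuesday's | Saturday's |
|---|---|---|---|---|---|---|---|---|
| substrate | 0.055 M | 0.055 M | 0.055 M | 0.028 M | 0.055 M | 0.055 M | 0.055 M (fed, over 40 min) | 0.055 M (in portions, 3, over 40 min) |
| reagent | 0.066 M | 0.033 M | 0.13 M | 0.066 M | 0.0660 M | 0.0660 M (fed, over 40 min) | 0.0660 M | 0.0660 M |
| temperature | 20 °C | 31 °C | 20 °C | 31 °C | 25 °C |  | 25 °C | 25 °C |
| remark | run made earlier | run made earlier | run made earlier | run made earlier | everything together at the start | the addition at −5 °C, then warmed to 25 °C; the feed brings no volume worth counting | all else is in the flask from the start; the feed brings no volume worth counting | first portion at the start, last at 40 min |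
| time |  |  |  |  | 50 min | 50 min | 50 min | 50 min |

- zeta (time / min: target / %, side product / %): 4.00: 1, 3; 8.00: 0, 0; 12.0: 3, 0; 15.0: 0, 0; 20.0: 0, 0; 25.0: 1, 1; 30.0: 0, 3
- epsilon (time / min: target / %, side product / %): 5.00: 0, 2; 8.00: 4, 0; 12.0: 2, 2; 15.0: 1, 0; 25.0: 1, 1; 40.0: 1, 2; 60.0: 3, 2
- eta (time / min: target / %, side product / %): 3.00: 1, 0; 10.0: 0, 0; 15.0: 0, 1; 25.0: 5, 0; 40.0: 19, 2; 50.0: 41, 6; 60.0: 65, 9
- theta (time / min: target / %, side product / %): 12.0: 1, 0; 25.0: 3, 0; 40.0: 6, 1; 50.0: 7, 1; 60.0: 12, 5

(scatter of a reading: 1.5 percentage points)

- in percentages every species weighs as the substrate in it: one side product counts as two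
- the numbers in the tables scatter by 1.5 percentage points (one standard deviation)
- on the list of suspects stand: substrate + reagent + target -> 2 target; substrate + reagent -> target; substrate + target -> side product

- which flask leads in share of target in target plus side product ("all alike" within 1.5 percentage points) (Wednesday's / Friday's / Tuesday's / Saturday's / all alike)
- share of target in target plus side product at the end, Wednesday's
- share of target in target plus side product at the end, Friday's
- share of target in target plus side product at the end, Tuesday's
- share of target in target plus side product at the end, Saturday's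

I read the eta run first: it lags, then reaches 65 % target with 9 % side product at 60.0 min. Autocatalysis needs substrate, target and reagent, while the loss to side product needs substrate and target, so in their ratio reagent remains. Each side product removes one target and counts as two. Taking eta's reagent as charged gives, as a reading at 20 °C, the break-even reagent 0.00842 M, the reagent concentration at which the two steps run equally fast. The selectivity of autocatalytic target is then (reagent − break-even)/(reagent + break-even).

Reagent comes first: Wednesday's, Friday's, Tuesday's and Saturday's take the same 0.0660 M, and with the break-even carried unchanged from 20 °C to 25 °C I estimate 77.4 % for autocatalytic target, an estimate that assumes the break-even stays put between those temperatures. Dosing comes next. Substrate cancels in the ratio, so feeding leaves 77.4 % alone. But Tuesday's mean substrate during the feed, 0.0275 M, is lower than Wednesday's 0.055 M, and Saturday's portions average the same. Autocatalysis loses through substrate and again through target not yet made, so the direct step, substrate + reagent → target, should gain weight in both, and its target starts without side product. Temperature comes last. The zeta run reads at most 3 % target through 30.0 min at 20 °C, and Friday's sits at −5 °C for 40 min, then has 10.0 min at 25 °C. I therefore put Friday's first and the others near 77.4 %.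

The forecast names Friday's, with 81 % for Wednesday's, 93 % for Friday's, 84 % for Tuesday's and 84 % for Saturday's, on the ground that “only direct-step target is free of side product”. Its Wednesday's stands above my 77.4 %.

Friday's leads with 88.7 %, holding 0.178 % target and 0.0226 % side product at 50.0 min; Wednesday's gives 76.0 %, Tuesday's 79.5 % and Saturday's 79.5 %.

    substrate + reagent + target → 2 target (k = 0.476 L² mol⁻² s⁻¹, Ea = 38.0 kJ mol⁻¹)
    substrate + reagent → target (k = 2.61 × 10⁻⁵ L mol⁻¹ s⁻¹, Ea = 87.0 kJ mol⁻¹)
    substrate + target → side product (k = 0.00433 L mol⁻¹ s⁻¹, Ea = 55.0 kJ mol⁻¹)
    (constants at 25 °C)

Wednesday's lies 1.4 percentage points below the 77.4 % that 0.00842 M, read at 20 °C, gave. Charged with 0.14 M of substrate at the same reagent, Friday's neighbour falls to 80.3 %, within 2.9 points of that 77.4 %.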